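## Retrosynthetic overview

1. Target 24 ⇐ desilylation and C5 acetylation of hydroxy lactone 22; the exo-methylene comes from decarboxylative Mannich methylenation of an α-carboxy ε-lactone.
2. Ring B (ε-lactone, formed second) ⇐ biomimetic 7-exo opening of a (4R,5R)-epoxide by a C15 malonic acid, with inversion at C4.
3. Ring A (14-membered carbocycle, formed first) ⇐ nickel-catalysed reductive ynal macrocyclization making C12–C13, the 11E olefin and the C13–O centre.
4. Acyclic ynal ⇐ Stille propynylation at C10, Shi epoxidation of the 4E olefin, and the new copper-catalysed enantioselective B-alkyl conjugate addition (C1–C2 bond, C1 stereocentre).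
5. Building blocks: neryl acetate (C3–C10, C18, C19; brings 8Z), 3-(TBSO)propanal (C1, C14, C13), dimethyl malonate (C15, C16).

Assumption: locants follow cembrane numbering (C1 = ring CH carrying C15; lactone C16(=O)–O–C4; OAc on C5; OH on C13; methyls C18, C19, C20 on C4, C8, C12), and compounds 1, 2 and 4 are bought.

## Route

Step 1
Reactants: 1 3-(tert-butyldimethylsilyloxy)propanal; 2 dimethyl malonate
Product: 3 dimethyl 2-[3-(tert-butyldimethylsilyloxy)propylidene]malonate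
Conditions: piperidine (0.1 equiv), AcOH (0.1 equiv), 4 Å MS, CH2Cl2, rt
Reagents that add atoms: none
Why: Knoevenagel condensation of an unhindered aldehyde under piperidinium acetate catalysis with water removal; no stereocentre is formed.

Step 2
Reactants: 4 neryl acetate [(2Z)-3,7-dimethylocta-2,6-dien-1-yl acetate]
Product: 5 (2Z,6E)-8-hydroxy-3,7-dimethylocta-2,6-dien-1-yl acetate
Conditions: SeO2 (0.3 equiv), t-BuOOH (3 equiv), salicylic acid (0.1 equiv), CH2Cl2, rt
Reagents that add atoms: selenium dioxide, O=[Se]=O; tert-butyl hydroperoxide, CC(C)(C)OO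
Why: Riley allylic oxidation (ene reaction, then [2,3] shift) attacks the E-methyl of the electron-rich terminal olefin, while the 2,3-olefin is deactivated by its allylic acetate, so the 6E alcohol results.

Step 3
Reactants: 5 (2Z,6E)-8-hydroxy-3,7-dimethylocta-2,6-dien-1-yl acetate
Product: 6 (2E,6Z)-8-acetoxy-2,6-dimethylocta-2,6-dienal
Conditions: MnO2 (15 equiv), CH2Cl2, rt
Reagents that add atoms: none
Why: MnO2 oxidation is selective for the allylic alcohol and keeps both olefin geometries.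

Step 4
Reactants: 6 (2E,6Z)-8-acetoxy-2,6-dimethylocta-2,6-dienal
Product: 7 (2Z,6E)-3,7-dimethylnona-2,6,8-trien-1-yl acetate
Conditions: Ph3PCH3Br, KN(SiMe3)2, THF, 0 °C; then 6, −78 → 0 °C
Reagents that add atoms: methyltriphenylphosphonium bromide, C[P+](c1ccccc1)(c1ccccc1)c1ccccc1.[Br-]
Why: Wittig methylenation of the enal is much faster than attack on the acetate at low temperature and gives the terminal diene with the 6E olefin intact.

Step 5
Reactants: 7 (2Z,6E)-3,7-dimethylnona-2,6,8-trien-1-yl acetate; 3 dimethyl 2-[3-(tert-butyldimethylsilyloxy)propylidene]malonate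
Product: 10 dimethyl 2-[(3S,6E,10Z)-12-acetoxy-1-(tert-butyldimethylsilyloxy)-6,10-dimethyldodeca-6,10-dien-3-yl]malonate, via alkylborane 8 (not isolated), via methoxyborate 9 (not isolated)
Conditions: 9-BBN dimer (0.55 equiv), THF, 0 °C → rt; KOMe (1.1 equiv); then CuCl (5 mol%), (R)-DTBM-SEGPHOS (6 mol%), 3 (0.9 equiv), THF/1,4-dioxane, 10 °C; AcOH quench
Reagents that add atoms: 9-borabicyclo[3.3.1]nonane, B1C2CCCC1CCC2 (boron unit of 8 and 9 only); potassium methoxide, C[O-].[K+] (methoxide and potassium of 9 only); nothing but hydrogen stays in 10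
Why: Proposed new method: an enantioselective copper-catalysed 1,4-addition of a B-alkyl-9-BBN to an aliphatic alkylidene malonate, which makes the C1–C2 bond, joins the two halves and sets C1 (S): 9-BBN hydroborates only the terminal vinyl group, methoxide turns 8 into borate 9, its primary alkyl group transmetalates to the chiral bisphosphine complex of monovalent copper, the alkylcopper carbocuprates the electron-poor C=C of 3 on the π-face left open by the ligand (both esters are identical, so only facial choice matters), and the copper malonate enolate is released by the next borate; the closest known reactions are copper-catalysed conjugate additions of alkyl-9-BBN reagents to activated enones and copper/chiral-phosphine additions of dialkylzincs to alkylidene malonates; the ligand antipode giving 3S is fixed in a model run.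

Step 6
Reactants: 10 dimethyl 2-[(3S,6E,10Z)-12-acetoxy-1-(tert-butyldimethylsilyloxy)-6,10-dimethyldodeca-6,10-dien-3-yl]malonate
Product: 11 dimethyl 2-[(3S,6R,7R,10Z)-12-acetoxy-1-(tert-butyldimethylsilyloxy)-6,7-epoxy-6,10-dimethyldodec-10-en-3-yl]malonate
Conditions: 1,2:4,5-di-O-isopropylidene-β-D-erythro-2,3-hexodiulo-2,6-pyranose (Shi ketone, 0.3 equiv), Oxone (2KHSO5·KHSO4·K2SO4, 1.4 equiv KHSO5), K2CO3, n-Bu4NHSO4 (cat.), MeCN/CH2(OMe)2/aq. Na2B4O7 buffer, pH 10.5, 0 °C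
Reagents that add atoms: potassium peroxymonosulfate (active part of Oxone), [K+].[O-]S(=O)(=O)OO
Why: Shi asymmetric epoxidation (chiral dioxirane, spiro transition state) gives the (R,R)-epoxide of the only electron-rich E-trisubstituted olefin under catalyst control, the Z-olefin being deactivated by its allylic acetate.

Step 7
Reactants: 11 dimethyl 2-[(3S,6R,7R,10Z)-12-acetoxy-1-(tert-butyldimethylsilyloxy)-6,7-epoxy-6,10-dimethyldodec-10-en-3-yl]malonate
Product: 12 dimethyl 2-[(3S,6R,7R,10Z)-1-(tert-butyldimethylsilyloxy)-6,7-epoxy-12-hydroxy-6,10-dimethyldodec-10-en-3-yl]malonate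
Conditions: K2CO3 (0.2 equiv), MeOH, 0 °C
Reagents that add atoms: none
Why: Base-catalysed transesterification (methanolysis) removes the acetate; the methyl esters are unchanged in methanol and the epoxide and silyl ether are inert at 0 °C.

Step 8
Reactants: 12 dimethyl 2-[(3S,6R,7R,10Z)-1-(tert-butyldimethylsilyloxy)-6,7-epoxy-12-hydroxy-6,10-dimethyldodec-10-en-3-yl]malonate
Product: 14 dimethyl 2-[(3S,6R,7R,10Z)-1-(tert-butyldimethylsilyloxy)-12-chloro-6,7-epoxy-6,10-dimethyldodec-10-en-3-yl]malonate, via mesylate 13 (not isolated)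
Conditions: MsCl, Et3N, CH2Cl2, −30 °C; then LiCl, DMF, 0 °C
Reagents that add atoms: methanesulfonyl chloride, CS(=O)(=O)Cl (mesyl group of 13 only); lithium chloride, [Li+].[Cl-] (chlorine of 14)
Why: Mesylation followed by SN2 displacement with chloride converts the primary allylic alcohol without ionisation, so the 10Z geometry is kept.

Step 9
Reactants: 14 dimethyl 2-[(3S,6R,7R,10Z)-1-(tert-butyldimethylsilyloxy)-12-chloro-6,7-epoxy-6,10-dimethyldodec-10-en-3-yl]malonate
Product: 15 dimethyl 2-[(3S,6R,7R,10Z)-1-(tert-butyldimethylsilyloxy)-6,7-epoxy-6,10-dimethylpentadec-10-en-13-yn-3-yl]malonate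
Conditions: tributyl(prop-1-yn-1-yl)stannane (1.3 equiv), Pd2(dba)3 (2.5 mol%), AsPh3 (10 mol%), THF, 40 °C
Reagents that add atoms: tributyl(prop-1-yn-1-yl)stannane, CC#C[Sn](CCCC)(CCCC)CCCC
Why: Stille allyl–alkynyl coupling under neutral conditions (the malonate C–H is not deprotonated); fast alkynyl transmetalation and reductive elimination at the primary allyl terminus outrun syn–anti isomerisation, keeping the Z olefin.

Step 10
Reactants: 15 dimethyl 2-[(3S,6R,7R,10Z)-1-(tert-butyldimethylsilyloxy)-6,7-epoxy-6,10-dimethylpentadec-10-en-13-yn-3-yl]malonate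
Product: 16 dimethyl 2-[(3S,6R,7R,10Z)-6,7-epoxy-1-hydroxy-6,10-dimethylpentadec-10-en-13-yn-3-yl]malonate
Conditions: n-Bu4NF, AcOH (1:1), THF, 0 °C → rt
Reagents that add atoms: none
Why: Fluoride desilylation buffered with acetic acid frees the primary alcohol without enolising the malonate toward the epoxide.

Step 11
Reactants: 16 dimethyl 2-[(3S,6R,7R,10Z)-6,7-epoxy-1-hydroxy-6,10-dimethylpentadec-10-en-13-yn-3-yl]malonate
Product: 17 dimethyl 2-[(3S,6R,7R,10Z)-6,7-epoxy-6,10-dimethyl-1-oxopentadec-10-en-13-yn-3-yl]malonate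
Conditions: (n-Pr4N)RuO4 (5 mol%), N-methylmorpholine N-oxide, 4 Å MS, CH2Cl2, rt
Reagents that add atoms: none
Why: Ley–Griffith oxidation is neutral and stops at the aldehyde, leaving epoxide, alkyne and olefins untouched.

Step 12
Reactants: 17 dimethyl 2-[(3S,6R,7R,10Z)-6,7-epoxy-6,10-dimethyl-1-oxopentadec-10-en-13-yn-3-yl]malonate
Product: 18 dimethyl 2-[(1S,4R,5R,8Z,11E,13S)-4,5-epoxy-4,8,12-trimethyl-13-(triisopropylsilyloxy)cyclotetradeca-8,11-dien-1-yl]malonate
Conditions: Ni(cod)2 (20 mol%), 1,3-bis(2,4,6-trimethylphenyl)imidazol-2-ylidene (20 mol%), i-Pr3SiH (3 equiv), THF, 0.005 M, slow addition, rt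
Reagents that add atoms: triisopropylsilane, CC(C)[SiH](C(C)C)C(C)C
Why: Nickel-catalysed reductive alkyne–aldehyde coupling run as an ynal macrocyclization: zerovalent nickel with the small carbene joins the aldehyde carbon to the methyl-bearing alkyne carbon, and Si–H σ-bond metathesis then cis C–H reductive elimination give the 11E olefin and the C13 silyl ether; the 13S centre rests on substrate control in the macrocyclic transition state and is the uncertain point.

Step 13
Reactants: 18 dimethyl 2-[(1S,4R,5R,8Z,11E,13S)-4,5-epoxy-4,8,12-trimethyl-13-(triisopropylsilyloxy)cyclotetradeca-8,11-dien-1-yl]malonate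
Product: 20 (1S,4S,5R,8Z,11E,13S)-15-carboxy-5-hydroxy-13-(triisopropylsilyloxy)cembra-8,11-dien-16,4-olide (C15 epimers), via malonic acid 19 (not isolated)
Conditions: KOSiMe3 (2.4 equiv), THF, rt → 40 °C; then MsOH (2.5 equiv), CH2Cl2, −20 °C → rt
Reagents that add atoms: potassium trimethylsilanolate, C[Si](C)(C)[O-].[K+]
Why: Anhydrous silanolate ester cleavage, then a biomimetic acid-catalysed 7-exo-tet epoxide-opening lactonization in which a malonic carboxyl attacks the protonated epoxide at the tertiary carbon C4 with inversion (4R → 4S), while C5 keeps its oxygen and configuration (5R); no water is present to compete.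

Step 14
Reactants: 20 (1S,4S,5R,8Z,11E,13S)-15-carboxy-5-hydroxy-13-(triisopropylsilyloxy)cembra-8,11-dien-16,4-olide
Product: 22 (1S,4S,5R,8Z,11E,13S)-5-hydroxy-13-(triisopropylsilyloxy)cembra-8,11,15(17)-trien-16,4-olide, via Mannich base 21 (not isolated)
Conditions: (CH2O)n, Et2NH, THF, 65 °C
Reagents that add atoms: formaldehyde (as paraformaldehyde), C=O; diethylamine, CCNCC (amino group of 21 only)
Why: Decarboxylative Mannich methylenation (Mannich reaction at the acidic C15–H, then loss of CO2 and Et2NH) installs the exo-methylene without touching any stereocentre.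

Step 15
Reactants: 22 (1S,4S,5R,8Z,11E,13S)-5-hydroxy-13-(triisopropylsilyloxy)cembra-8,11,15(17)-trien-16,4-olide
Product: 23 (1S,4S,5R,8Z,11E,13S)-5-acetoxy-13-(triisopropylsilyloxy)cembra-8,11,15(17)-trien-16,4-olide
Conditions: Ac2O, DMAP (cat.), pyridine, CH2Cl2, rt
Reagents that add atoms: acetic anhydride, CC(=O)OC(C)=O
Why: DMAP-catalysed acetylation of the only free hydroxyl (C5), the C13 oxygen being masked as the silyl ether delivered in step 12.

Step 16
Reactants: 23 (1S,4S,5R,8Z,11E,13S)-5-acetoxy-13-(triisopropylsilyloxy)cembra-8,11,15(17)-trien-16,4-olide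
Product: 24 (1S,4S,5R,8Z,11E,13S)-5-acetoxy-13-hydroxycembra-8,11,15(17)-trien-16,4-olide (CNP0130972.9)
Conditions: HF·pyridine, pyridine, THF, 0 °C → rt
Reagents that add atoms: none
Why: Buffered fluoride desilylation frees the allylic C13 alcohol without acetate migration or addition to the α-methylene lactone.

## Compound list

1 | 3-(tert-butyldimethylsilyloxy)propanal | O=CCCO[Si](C)(C)C(C)(C)C | starting material
2 | dimethyl malonate | COC(=O)CC(=O)OC | starting material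
3 | dimethyl 2-[3-(tert-butyldimethylsilyloxy)propylidene]malonate | COC(=O)C(=CCCO[Si](C)(C)C(C)(C)C)C(=O)OC | intermediate
4 | neryl acetate | CC(C)=CCC/C(C)=C\COC(C)=O | starting material
5 | (2Z,6E)-8-hydroxy-3,7-dimethylocta-2,6-dien-1-yl acetate | OC/C(C)=C/CC/C(C)=C\COC(C)=O | intermediate
6 | (2E,6Z)-8-acetoxy-2,6-dimethylocta-2,6-dienal | O=C/C(C)=C/CC/C(C)=C\COC(C)=O | intermediate
7 | (2Z,6E)-3,7-dimethylnona-2,6,8-trien-1-yl acetate | C=C/C(C)=C/CC/C(C)=C\COC(C)=O | intermediate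
8 | B-[(3E,7Z)-9-acetoxy-3,7-dimethylnona-3,7-dien-1-yl]-9-borabicyclo[3.3.1]nonane (not isolated) | B1(CC/C(C)=C/CC/C(C)=C\COC(C)=O)C2CCCC1CCC2 | intermediate
9 | potassium B-methoxy borate of 8 (not isolated) | CO[B-]1(CC/C(C)=C/CC/C(C)=C\COC(C)=O)C2CCCC1CCC2.[K+] | intermediate
10 | dimethyl 2-[(3S,6E,10Z)-12-acetoxy-1-(tert-butyldimethylsilyloxy)-6,10-dimethyldodeca-6,10-dien-3-yl]malonate | COC(=O)C([C@H](CCO[Si](C)(C)C(C)(C)C)CC/C(C)=C/CC/C(C)=C\COC(C)=O)C(=O)OC | intermediate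
11 | dimethyl 2-[(3S,6R,7R,10Z)-12-acetoxy-1-(tert-butyldimethylsilyloxy)-6,7-epoxy-6,10-dimethyldodec-10-en-3-yl]malonate | COC(=O)C([C@H](CCO[Si](C)(C)C(C)(C)C)CC[C@@]1(C)O[C@@H]1CC/C(C)=C\COC(C)=O)C(=O)OC | intermediate
12 | dimethyl 2-[(3S,6R,7R,10Z)-1-(tert-butyldimethylsilyloxy)-6,7-epoxy-12-hydroxy-6,10-dimethyldodec-10-en-3-yl]malonate | COC(=O)C([C@H](CCO[Si](C)(C)C(C)(C)C)CC[C@@]1(C)O[C@@H]1CC/C(C)=C\CO)C(=O)OC | intermediate
13 | 12-methanesulfonate of 12 (not isolated) | COC(=O)C([C@H](CCO[Si](C)(C)C(C)(C)C)CC[C@@]1(C)O[C@@H]1CC/C(C)=C\COS(C)(=O)=O)C(=O)OC | intermediate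
14 | dimethyl 2-[(3S,6R,7R,10Z)-1-(tert-butyldimethylsilyloxy)-12-chloro-6,7-epoxy-6,10-dimethyldodec-10-en-3-yl]malonate | COC(=O)C([C@H](CCO[Si](C)(C)C(C)(C)C)CC[C@@]1(C)O[C@@H]1CC/C(C)=C\CCl)C(=O)OC | intermediate
15 | dimethyl 2-[(3S,6R,7R,10Z)-1-(tert-butyldimethylsilyloxy)-6,7-epoxy-6,10-dimethylpentadec-10-en-13-yn-3-yl]malonate | COC(=O)C([C@H](CCO[Si](C)(C)C(C)(C)C)CC[C@@]1(C)O[C@@H]1CC/C(C)=C\CC#CC)C(=O)OC | intermediate
16 | dimethyl 2-[(3S,6R,7R,10Z)-6,7-epoxy-1-hydroxy-6,10-dimethylpentadec-10-en-13-yn-3-yl]malonate | COC(=O)C([C@H](CCO)CC[C@@]1(C)O[C@@H]1CC/C(C)=C\CC#CC)C(=O)OC | intermediate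
17 | dimethyl 2-[(3S,6R,7R,10Z)-6,7-epoxy-6,10-dimethyl-1-oxopentadec-10-en-13-yn-3-yl]malonate | COC(=O)C([C@H](CC=O)CC[C@@]1(C)O[C@@H]1CC/C(C)=C\CC#CC)C(=O)OC | intermediate
18 | dimethyl 2-[(1S,4R,5R,8Z,11E,13S)-4,5-epoxy-4,8,12-trimethyl-13-(triisopropylsilyloxy)cyclotetradeca-8,11-dien-1-yl]malonate | COC(=O)C(C(=O)OC)[C@H]1CC[C@@]2(C)O[C@@H]2CC/C(C)=C\C/C=C(C)/[C@@H](O[Si](C(C)C)(C(C)C)C(C)C)C1 | intermediate
19 | malonic acid corresponding to 18 (not isolated) | OC(=O)C(C(=O)O)[C@H]1CC[C@@]2(C)O[C@@H]2CC/C(C)=C\C/C=C(C)/[C@@H](O[Si](C(C)C)(C(C)C)C(C)C)C1 | intermediate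
20 | (1S,4S,5R,8Z,11E,13S)-15-carboxy-5-hydroxy-13-(triisopropylsilyloxy)cembra-8,11-dien-16,4-olide (C15 epimers) | O=C(O)C1C(=O)O[C@@]2(C)CC[C@H]1C[C@H](O[Si](C(C)C)(C(C)C)C(C)C)/C(C)=C/C/C=C(/C)CC[C@H]2O | intermediate
21 | 15-(diethylaminomethyl) Mannich base of 20 (not isolated) | CCN(CC)CC1(C(=O)O)C(=O)O[C@@]2(C)CC[C@H]1C[C@H](O[Si](C(C)C)(C(C)C)C(C)C)/C(C)=C/C/C=C(/C)CC[C@H]2O | intermediate
22 | (1S,4S,5R,8Z,11E,13S)-5-hydroxy-13-(triisopropylsilyloxy)cembra-8,11,15(17)-trien-16,4-olide | C=C1C(=O)O[C@@]2(C)CC[C@H]1C[C@H](O[Si](C(C)C)(C(C)C)C(C)C)/C(C)=C/C/C=C(/C)CC[C@H]2O | intermediate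
23 | (1S,4S,5R,8Z,11E,13S)-5-acetoxy-13-(triisopropylsilyloxy)cembra-8,11,15(17)-trien-16,4-olide | C=C1C(=O)O[C@@]2(C)CC[C@H]1C[C@H](O[Si](C(C)C)(C(C)C)C(C)C)/C(C)=C/C/C=C(/C)CC[C@H]2OC(C)=O | intermediate
24 | (1S,4S,5R,8Z,11E,13S)-5-acetoxy-13-hydroxycembra-8,11,15(17)-trien-16,4-olide | C=C1C(=O)O[C@@]2(C)CC[C@H]1C[C@H](O)/C(C)=C/C/C=C(/C)CC[C@H]2OC(C)=O | target

## Step count and risk

Total: 16 steps. Longest linear sequence: 15 steps (4 → 24, steps 2–16); step 1 is a one-step branch.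

**Step 5 (the proposed new method).** Transmetalation of a functionalised alkylborate and the level of facial control on an aliphatic alkylidene malonate are unproven, and the acetate must survive the borate/methoxide. Fallback with known chemistry, setting out from 7 and coming back at 10: 7 is hydroborated as before and 8 is used in a B-alkyl Suzuki–Miyaura coupling with (E)-3-iodoprop-2-en-1-ol (PdCl2(dppf), AsPh3, Cs2CO3, DMF/THF/H2O, rt). This gives (2E,6E,10Z)-12-acetoxy-6,10-dimethyldodeca-2,6,10-trien-1-ol F1. Methyl chloroformate and pyridine give its methyl carbonate (2E,6E,10Z)-12-acetoxy-6,10-dimethyldodeca-2,6,10-trien-1-yl methyl carbonate F2. Iridium-catalysed asymmetric allylic alkylation ([Ir(cod)Cl]2, a chiral phosphoramidite of the antipode that gives 3S, sodium salt of 2, THF, rt) attacks only the carbonate and gives the branched dimethyl 2-[(3S,6E,10Z)-12-acetoxy-6,10-dimethyldodeca-1,6,10-trien-3-yl]malonate F3. 9-BBN then NaBO3·4H2O converts the new vinyl group into dimethyl 2-[(3S,6E,10Z)-12-acetoxy-1-hydroxy-6,10-dimethyldodeca-6,10-dien-3-yl]malonate F4, and TBSCl/imidazole gives 10.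

**Step 12 (macrocyclization).** The regiochemistry of alkyne insertion, the C13 configuration, and the tolerance of zerovalent nickel for the malonate C–H and the epoxide are all uncertain. Fallback setting out from 16 and coming back at 18: hydrozirconation–iodination of the methyl alkyne (Cp2Zr(H)Cl in excess, THF, then I2) gives dimethyl 2-[(3S,6R,7R,10Z,13E)-6,7-epoxy-1-hydroxy-14-iodo-6,10-dimethylpentadeca-10,13-dien-3-yl]malonate F5. Ley–Griffith oxidation gives dimethyl 2-[(3S,6R,7R,10Z,13E)-6,7-epoxy-14-iodo-6,10-dimethyl-1-oxopentadeca-10,13-dien-3-yl]malonate F6. Nozaki–Hiyama–Kishi macrocyclization (CrCl2, NiCl2 cat., DMSO/THF, 0.003 M) closes the ring to dimethyl 2-[(1S,4R,5R,8Z,11E,13S)-4,5-epoxy-13-hydroxy-4,8,12-trimethylcyclotetradeca-8,11-dien-1-yl]malonate F7. If C13 epimers form, the mixture is oxidised (Dess–Martin periodinane) to dimethyl 2-[(1S,4R,5R,8Z,11E)-4,5-epoxy-4,8,12-trimethyl-13-oxocyclotetradeca-8,11-dien-1-yl]malonate F8, which is reduced back to the 13S alcohol with (R)-2-methyl-CBS-oxazaborolidine and BH3·SMe2 (alkenyl as the large group). i-Pr3SiOTf/2,6-lutidine then gives 18.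

**Step 13 (epoxide-opening lactonization on the macrocycle).** Transannular attack of the C8=C9 olefin on the activated epoxide, hydride shift or elimination may beat the 7-exo carboxyl attack. Fallback setting out from 15 and coming back at 20, closing ring B before ring A so that no transannular path exists: KOSiMe3 (1.0 equiv) cleaves one ester of 15, and MsOH (1.0 equiv) in CH2Cl2 triggers the same invertive 7-exo opening. This gives methyl (4S,7S)-4-[2-(tert-butyldimethylsilyloxy)ethyl]-7-[(1R,4Z)-1-hydroxy-4-methylnon-4-en-7-yn-1-yl]-7-methyl-2-oxooxepane-3-carboxylate F9. n-Bu4NF/AcOH gives methyl (4S,7S)-4-(2-hydroxyethyl)-7-[(1R,4Z)-1-hydroxy-4-methylnon-4-en-7-yn-1-yl]-7-methyl-2-oxooxepane-3-carboxylate F10. TEMPO/PhI(OAc)2 oxidises only the primary alcohol to methyl (4S,7S)-7-[(1R,4Z)-1-hydroxy-4-methylnon-4-en-7-yn-1-yl]-7-methyl-2-oxo-4-(2-oxoethyl)oxepane-3-carboxylate F11. The nickel-catalysed reductive macrocyclization of step 12 gives methyl (1S,4S,5R,8Z,11E,13S)-5-hydroxy-13-(triisopropylsilyloxy)cembra-8,11-dien-16,4-olide-15-carboxylate F12, and SN2 demethylation with LiI in pyridine (reflux) gives 20.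

## Further compounds

F1 | step 5 | (2E,6E,10Z)-12-acetoxy-6,10-dimethyldodeca-2,6,10-trien-1-ol | OC/C=C/CC/C(C)=C/CC/C(C)=C\COC(C)=O
F2 | step 5 | (2E,6E,10Z)-12-acetoxy-6,10-dimethyldodeca-2,6,10-trien-1-yl methyl carbonate | COC(=O)OC/C=C/CC/C(C)=C/CC/C(C)=C\COC(C)=O
F3 | step 5 | dimethyl 2-[(3S,6E,10Z)-12-acetoxy-6,10-dimethyldodeca-1,6,10-trien-3-yl]malonate | COC(=O)C([C@H](C=C)CC/C(C)=C/CC/C(C)=C\COC(C)=O)C(=O)OC
F4 | step 5 | dimethyl 2-[(3S,6E,10Z)-12-acetoxy-1-hydroxy-6,10-dimethyldodeca-6,10-dien-3-yl]malonate | COC(=O)C([C@H](CCO)CC/C(C)=C/CC/C(C)=C\COC(C)=O)C(=O)OC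
F5 | step 12 | dimethyl 2-[(3S,6R,7R,10Z,13E)-6,7-epoxy-1-hydroxy-14-iodo-6,10-dimethylpentadeca-10,13-dien-3-yl]malonate | COC(=O)C([C@H](CCO)CC[C@@]1(C)O[C@@H]1CC/C(C)=C\C/C=C(C)/I)C(=O)OC
F6 | step 12 | dimethyl 2-[(3S,6R,7R,10Z,13E)-6,7-epoxy-14-iodo-6,10-dimethyl-1-oxopentadeca-10,13-dien-3-yl]malonate | COC(=O)C([C@H](CC=O)CC[C@@]1(C)O[C@@H]1CC/C(C)=C\C/C=C(C)/I)C(=O)OC
F7 | step 12 | dimethyl 2-[(1S,4R,5R,8Z,11E,13S)-4,5-epoxy-13-hydroxy-4,8,12-trimethylcyclotetradeca-8,11-dien-1-yl]malonate | COC(=O)C(C(=O)OC)[C@H]1CC[C@@]2(C)O[C@@H]2CC/C(C)=C\C/C=C(C)/[C@@H](O)C1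
F8 | step 12 | dimethyl 2-[(1S,4R,5R,8Z,11E)-4,5-epoxy-4,8,12-trimethyl-13-oxocyclotetradeca-8,11-dien-1-yl]malonate | COC(=O)C(C(=O)OC)[C@H]1CC[C@@]2(C)O[C@@H]2CC/C(C)=C\C/C=C(C)/C(=O)C1
F9 | step 13 | methyl (4S,7S)-4-[2-(tert-butyldimethylsilyloxy)ethyl]-7-[(1R,4Z)-1-hydroxy-4-methylnon-4-en-7-yn-1-yl]-7-methyl-2-oxooxepane-3-carboxylate | COC(=O)C1C(=O)O[C@](C)([C@H](O)CC/C(C)=C\CC#CC)CC[C@H]1CCO[Si](C)(C)C(C)(C)C
F10 | step 13 | methyl (4S,7S)-4-(2-hydroxyethyl)-7-[(1R,4Z)-1-hydroxy-4-methylnon-4-en-7-yn-1-yl]-7-methyl-2-oxooxepane-3-carboxylate | COC(=O)C1C(=O)O[C@](C)([C@H](O)CC/C(C)=C\CC#CC)CC[C@H]1CCO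
F11 | step 13 | methyl (4S,7S)-7-[(1R,4Z)-1-hydroxy-4-methylnon-4-en-7-yn-1-yl]-7-methyl-2-oxo-4-(2-oxoethyl)oxepane-3-carboxylate | COC(=O)C1C(=O)O[C@](C)([C@H](O)CC/C(C)=C\CC#CC)CC[C@H]1CC=O
F12 | step 13 | methyl (1S,4S,5R,8Z,11E,13S)-5-hydroxy-13-(triisopropylsilyloxy)cembra-8,11-dien-16,4-olide-15-carboxylate | COC(=O)C1C(=O)O[C@@]2(C)CC[C@H]1C[C@H](O[Si](C(C)C)(C(C)C)C(C)C)/C(C)=C/C/C=C(/C)CC[C@H]2O
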